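**Assumption:** (2S)-steppogenin (5,7,2′,4′-tetrahydroxyflavanone, CAS 56486-94-3) is bought as the single enantiomer from a natural-product supplier and its ee is checked by chiral HPLC before use. It is a catalogue natural product sold in small packs, not a bulk chemical.

## Retrosynthetic overview

1. Kuwanon E ⇒ its 7,4′-bis-O-TIPS ether **6** (buffered fluoride desilylation last).
2. The C5′–CH2 (aryl–geranyl) bond of **6** ⇒ tandem aromatic Claisen/Cope ([3,3]/[3,3], "para-Claisen") of the 2′-O-geranyl ether **5**.
3. **5** ⇒ geraniol + the free 2′-OH of bis-silyl ether **3** (Mitsunobu).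
4. **3** ⇒ (2S)-steppogenin **1**, which supplies rings A, C and B and the C2 stereocentre intact.
5. No ring is formed in the route; the only skeletal bond made is C5′–C1″.

## Route

**Step 1**
Reactants: **1** (2S)-steppogenin; **2** triisopropylsilyl chloride
Product: **3** (2S)-5-hydroxy-2-[2-hydroxy-4-(triisopropylsilyloxy)phenyl]-7-(triisopropylsilyloxy)chroman-4-one
Conditions: TIPSCl (2.1 equiv), imidazole (4.5 equiv), DMF, 0 °C → rt
Reagents that add atoms: TIPSCl, CC(C)[Si](Cl)(C(C)C)C(C)C
Why: Kinetic phenol silylation takes the most acidic 7-OH and the unhindered 4′-OH, while the 5-OH is hydrogen-bonded to C4=O and the 2′-OH is shielded by the ortho C2 substituent; imidazole is too weak a base to open the flavanone, so C2 is untouched.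

**Step 2**
Reactants: **3** bis-TIPS ether; **4** geraniol
Product: **5** (2S)-2-[2-{[(2E)-3,7-dimethylocta-2,6-dien-1-yl]oxy}-4-(triisopropylsilyloxy)phenyl]-5-hydroxy-7-(triisopropylsilyloxy)chroman-4-one
Conditions: geraniol (1.15 equiv), PPh3 (1.2 equiv), DIAD (1.2 equiv), THF, 0 °C → rt
Reagents that add atoms: geraniol, CC(C)=CCC/C(C)=C/CO (delivers the C10H17 unit; its oxygen is lost as Ph3P=O)
Why: Mitsunobu etherification of the only non-chelated phenol (2′-OH) by SN2 at C1 of a primary allylic alcohol keeps the E-olefin and, being essentially neutral, does not trigger flavanone–chalcone opening at C2; the chelated 5-OH is much less reactive.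

**Step 3 (key step)**
Reactants: **5** 2′-O-geranyl ether
Product: **6** (2S)-2-{5-[(2E)-3,7-dimethylocta-2,6-dien-1-yl]-2-hydroxy-4-(triisopropylsilyloxy)phenyl}-5-hydroxy-7-(triisopropylsilyloxy)chroman-4-one
Conditions: PhNEt2, BSA (3 equiv), 170–180 °C (sealed tube or µw), ~1 h, Ar; then MeOH, rt, and cold 10% citric acid wash (cleaves the transient ArO–TMS, removes the aniline)
Reagents that add atoms: none (TMS from BSA is only a transient cap)
Why: Tandem aromatic Claisen/Cope rearrangement ([3,3] then [3,3]) moves the geranyl unit from O2′ via an ortho dienone (C1′ is quaternary and C3′ is crowded by OTIPS, so Cope outruns enolisation) to the only open para carbon C5′, where chair–chair double inversion restores the linear E-geranyl group; no bond at C2 is involved, and BSA caps the liberated 2′-OH so it cannot open the ring via a quinone methide/chalcone.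

**Step 4**
Reactants: **6** rearranged bis-TIPS ether
Product: **7** Kuwanon E, (2S)-2-{5-[(2E)-3,7-dimethylocta-2,6-dien-1-yl]-2,4-dihydroxyphenyl}-5,7-dihydroxychroman-4-one
Conditions: TBAF (2.4 equiv), AcOH (3 equiv), THF, 0 °C, 30 min
Reagents that add atoms: none
Why: Acetic-acid-buffered fluoride desilylation cleaves both aryl TIPS ethers without strong acid (no chroman formation from the 4′-OH/geranyl pair) and without free phenoxide base (no flavanone–chalcone equilibration), so (2S) is retained.

Any neryl (Z) isomer or 3′-linalyl regioisomer from step 3 is removed by chromatography on AgNO3-impregnated silica at the stage of **6** or **7**. The ee of **7** is checked by chiral HPLC/CD.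

## Compound list

1 | (2S)-steppogenin, (2S)-2-(2,4-dihydroxyphenyl)-5,7-dihydroxychroman-4-one | Oc1ccc([C@@H]2CC(=O)c3c(O)cc(O)cc3O2)c(O)c1 | starting material
2 | triisopropylsilyl chloride | CC(C)[Si](Cl)(C(C)C)C(C)C | starting material
3 | (2S)-5-hydroxy-2-[2-hydroxy-4-(TIPS-oxy)phenyl]-7-(TIPS-oxy)chroman-4-one | CC(C)[Si](Oc1ccc([C@@H]2CC(=O)c3c(O)cc(O[Si](C(C)C)(C(C)C)C(C)C)cc3O2)c(O)c1)(C(C)C)C(C)C | intermediate
4 | geraniol, (2E)-3,7-dimethylocta-2,6-dien-1-ol | CC(C)=CCC/C(C)=C/CO | starting material
5 | (2S)-2-[2-(geranyloxy)-4-(TIPS-oxy)phenyl]-5-hydroxy-7-(TIPS-oxy)chroman-4-one | CC(C)=CCC/C(C)=C/COc1cc(O[Si](C(C)C)(C(C)C)C(C)C)ccc1[C@@H]2CC(=O)c3c(O)cc(O[Si](C(C)C)(C(C)C)C(C)C)cc3O2 | intermediate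
6 | (2S)-2-[5-geranyl-2-hydroxy-4-(TIPS-oxy)phenyl]-5-hydroxy-7-(TIPS-oxy)chroman-4-one | CC(C)=CCC/C(C)=C/Cc1cc([C@@H]2CC(=O)c3c(O)cc(O[Si](C(C)C)(C(C)C)C(C)C)cc3O2)c(O)cc1O[Si](C(C)C)(C(C)C)C(C)C | intermediate
7 | Kuwanon E | CC(C)=CCC/C(C)=C/Cc1cc([C@@H]2CC(=O)c3c(O)cc(O)cc3O2)c(O)cc1O | target

## Summary

Total steps: 4. Longest linear sequence: 4.

Steps most likely to fail, with fallbacks:

1. **Step 3 (Claisen/Cope).** Risks are the 3′-linalyl ortho product, some neryl isomer, and ee erosion at 170–180 °C. Fallback: make the C5′–C bond by cross-coupling instead. Iodinate **3** at C5′ (NIS, para to the free 2′-OH), then Pd-catalysed Stille coupling with (E)-geranyl-SnBu3 at ≤60 °C, then desilylate.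
2. **Step 1 (2′- versus 4′-OH discrimination in the bis-silylation).** Fallback: silylate only the 7-OH (1 equiv TIPSCl, unambiguous) and carry the side chain on the more accessible O4′ as a tertiary 3,7-dimethylocta-1,6-dien-3-yl ether. This is made with dehydrolinalyl carbonate (CuCl2/DBU) followed by Lindlar reduction, and undergoes a single ortho-Claisen to C5′ at about 110 °C. The cost is an E/Z mixture that must be separated.
3. **Step 2 (Mitsunobu on a hindered phenol, with possible 5-O-alkylation or SN2′ leakage).** Fallback: Pd(0)-catalysed Tsuji–Trost O-allylation of **3** with geranyl methyl carbonate under neutral conditions, which gives the linear ether and allylates only the non-chelated phenol.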